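## Retrosynthetic overview

1. The target comes from global acetal cleavage of 27, which is assembled by an sp3–sp2 Negishi coupling (C2′–C3′) of the chroman alkyl iodide 15 with the (E)-alkenyl iodide 25 that carries the anti diol as an acetonide.
2. Benzene ring A is bought (3-methylsalicylic acid). Pyran ring B is the only ring of the target that is formed: a dirhodium carbenoid at the future C3 inserts into the C–H bond of an aryl sec-alkyl ether methine (future C2). This gives the C2–C3 bond, ring B and the quaternary stereocentre in one operation, with retention.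
3. Enabling feature: C2 of ring B is bonded to the ring oxygen O1, so in the ring-opened precursor it is a methine α to an aryl ether oxygen with a hydridic C–H bond. The C8 methyl on ring A (ortho to O1) and the acyl arm at C4a turn that C–H toward the carbenoid. C4 is carried as a ketone to hold the carbenoid and is removed afterwards.
4. The C2 configuration comes from (R)-butane-1,3-diol by Mitsunobu inversion. The side chain comes from geraniol: Sharpless epoxide → anti triol (inversion at the tertiary carbon) → terminal epoxide → propargylation → carboalumination/iodination for the (E)-trisubstituted olefin.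

Key step: step 8

Assumption: the target is taken exactly as drawn, i.e. (2S) at the chroman carbon, (3′E), and (7′S,8′R) in the side chain, which is the anti diol with respect to the parent E olefin.

## Route

Step 1
Reactants: 1 2-hydroxy-3-methylbenzoic acid
Product: 3 2,5-dihydroxy-3-methylbenzoic acid, via aryl sulfate 2 (not isolated)
Conditions: K2S2O8, aq. NaOH, 0 °C → rt; then conc. HCl, 90 °C
Reagents that add atoms: dipotassium peroxodisulfate (K2S2O8), [K+].[K+].[O-]S(=O)(=O)OOS(=O)(=O)[O-]
Why: Elbs persulfate oxidation: the phenolate attacks the peroxide oxygen through its para carbon, the only free position conjugated with the phenolate (both ortho positions are substituted), and the aryl sulfate is then hydrolysed by acid.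

Step 2
Reactants: 3 2,5-dihydroxy-3-methylbenzoic acid
Product: 4 methyl 2,5-dihydroxy-3-methylbenzoate
Conditions: MeOH, H2SO4 (cat.), reflux
Reagents that add atoms: methanol, CO
Why: Fischer esterification driven by methanol as solvent.

Step 3
Reactants: 4 methyl 2,5-dihydroxy-3-methylbenzoate
Product: 5 methyl 2-hydroxy-5-(methoxymethoxy)-3-methylbenzoate
Conditions: MOMCl (1.05 equiv), iPr2NEt, CH2Cl2, 0 °C → rt
Reagents that add atoms: chloromethyl methyl ether, COCCl
Why: Selective O-alkylation of the 5-hydroxyl, because the 2-hydroxyl is hydrogen-bonded to the ester carbonyl and flanked by the methyl and ester groups.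

Step 4
Reactants: 6 (R)-butane-1,3-diol
Product: 7 (R)-4-(benzyloxy)butan-2-ol
Conditions: NaH (1.0 equiv), THF, 0 °C; BnBr (1.0 equiv), Bu4NI (cat.), 0 °C → rt
Reagents that add atoms: benzyl bromide, BrCc1ccccc1
Why: Williamson etherification in which the less hindered primary alkoxide should be benzylated preferentially; the stereocentre is not touched.

Step 5
Reactants: 5 methyl 2-hydroxy-5-(methoxymethoxy)-3-methylbenzoate; 7 (R)-4-(benzyloxy)butan-2-ol
Product: 8 methyl 2-{[(2S)-4-(benzyloxy)butan-2-yl]oxy}-5-(methoxymethoxy)-3-methylbenzoate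
Conditions: PPh3, DIAD, THF, 0 °C → rt
Reagents that add atoms: none
Why: Mitsunobu etherification: the phenol, acidified by the ortho ester, displaces the oxyphosphonium group by SN2 with inversion, so the (R)-carbinol should give the (S)-aryl ether.

Step 6
Reactants: 8 methyl 2-{[(2S)-4-(benzyloxy)butan-2-yl]oxy}-5-(methoxymethoxy)-3-methylbenzoate
Product: 9 2-{[(2S)-4-(benzyloxy)butan-2-yl]oxy}-5-(methoxymethoxy)-3-methylbenzoic acid
Conditions: LiOH·H2O, THF–MeOH–H2O, 50 °C; then 1 M HCl to pH 4, 0 °C
Reagents that add atoms: lithium hydroxide (LiOH), [Li+].[OH-]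
Why: Ester saponification; the stereogenic carbon is an ether carbon without an acidic hydrogen and is not at risk, and the MOM and benzyl ethers are stable to base.

Step 7
Reactants: 9 2-{[(2S)-4-(benzyloxy)butan-2-yl]oxy}-5-(methoxymethoxy)-3-methylbenzoic acid
Product: 11 1-{2-[(2S)-4-(benzyloxy)butan-2-yl]oxy-5-(methoxymethoxy)-3-methylphenyl}-2-diazoethan-1-one, via mixed anhydride 10 (not isolated)
Conditions: iBuOCOCl, Et3N, THF, −15 °C; then CH2N2, Et2O, 0 °C → rt
Reagents that add atoms: diazomethane, C=[N+]=[N-]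
Why: Acylation of diazomethane by a mixed carbonic anhydride (first stage of the Arndt–Eistert sequence), chosen because it generates no HCl that could cleave the MOM ether.

Step 8
Reactants: 11 1-{2-[(2S)-4-(benzyloxy)butan-2-yl]oxy-5-(methoxymethoxy)-3-methylphenyl}-2-diazoethan-1-one
Product: 12 (2S)-2-[2-(benzyloxy)ethyl]-6-(methoxymethoxy)-2,8-dimethylchroman-4-one
Conditions: Rh2(OAc)4 (1 mol %), CH2Cl2, 40 °C, slow addition of 11
Reagents that add atoms: none
Why: Rh2(OAc)4 converts the diazoketone into an electrophilic rhodium carbenoid at the future C3, which inserts through a concerted three-centre, hydride-transfer-like transition state into the C–H bond of the ether methine (future C2), the most hydridic C–H within reach because it is tertiary and α to the aryl ether oxygen O1. The closest known reaction type is the dirhodium-catalysed intramolecular C–H insertion of 2-alkoxyaryl diazoketones α to the ether oxygen, which gives chroman-4-ones, together with the established retention of configuration when carbenoids insert into stereogenic methine C–H bonds. Ring B (the dihydropyranone) closes through a six-membered cyclic transition state (1,6-insertion; carbenoid carbon–C4–C4a–C8a–O1–C2) that forms the C2–C3 bond. The new quaternary stereocentre C2 is controlled by the (S)-configured ether carbon itself: the C–C bond replaces the C–H bond on the same face, so the (S)-ether should give (S)-C2 without any chiral ligand. The step needs chemoselectivity for C–H insertion over attack on the lone pair of O1 (five-membered oxonium ylide, then 1,2-shift or β-elimination) and over insertion into the 2-methyl or C1′ C–H bonds (seven-membered rings). The C8 methyl and the acyl arm flank O1 and turn the methine C–H toward the carbenoid, the ylide has no allyl or benzyl group on O1 to give it a low-barrier exit and can revert, and the desired insertion is the only six-membered one available.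

Step 9
Reactants: 12 (2S)-2-[2-(benzyloxy)ethyl]-6-(methoxymethoxy)-2,8-dimethylchroman-4-one
Product: 14 2-[(2R)-6-(methoxymethoxy)-2,8-dimethylchroman-2-yl]ethan-1-ol, via chroman-4-ol 13 (not isolated)
Conditions: H2 (4 atm), 10% Pd/C, AcOH–EtOAc, 50 °C
Reagents that add atoms: none
Why: Catalytic hydrogenation should reduce the aryl ketone to the benzylic alcohol 13, whose C–O bond (activated by the ortho ring oxygen O1) is hydrogenolysed to CH2 while the benzyl ether is cleaved in the same operation; C2 is untouched (its descriptor changes to R only because the CIP priorities change).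

Step 10
Reactants: 14 2-[(2R)-6-(methoxymethoxy)-2,8-dimethylchroman-2-yl]ethan-1-ol
Product: 15 (2R)-2-(2-iodoethyl)-6-(methoxymethoxy)-2,8-dimethylchroman
Conditions: I2, PPh3, imidazole, CH2Cl2, 0 °C → rt
Reagents that add atoms: iodine, II
Why: Appel-type iodination of the primary alcohol by SN2 at CH2 under neutral conditions that the MOM ether tolerates.

Step 11
Reactants: 16 geraniol
Product: 17 (2S,3S)-2,3-epoxygeraniol
Conditions: Ti(OiPr)4 (5 mol %), L-(+)-diethyl tartrate (6 mol %), t-BuOOH, 4 Å MS, CH2Cl2, −20 °C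
Reagents that add atoms: tert-butyl hydroperoxide, CC(C)(C)OO
Why: Sharpless asymmetric epoxidation: the allylic hydroxyl binds the titanium tartrate complex, which selects the 2,3-olefin over the 6,7-olefin and, with L-(+)-diethyl tartrate, should deliver oxygen to the face that gives the (2S,3S)-epoxide.

Step 12
Reactants: 17 (2S,3S)-2,3-epoxygeraniol
Product: 18 (2S,3R)-3,7-dimethyloct-6-ene-1,2,3-triol
Conditions: HClO4 (cat.), THF–H2O, 0 °C
Reagents that add atoms: water, O
Why: Acid-catalysed epoxide hydrolysis: water should attack the protonated epoxide at the tertiary carbon C3 with inversion while C2 keeps the epoxide oxygen, which sets the anti diol.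

Step 13
Reactants: 18 (2S,3R)-3,7-dimethyloct-6-ene-1,2,3-triol
Product: 20 (2R)-6-methyl-2-[(2S)-oxiran-2-yl]hept-5-en-2-ol, via primary tosylate 19 (not isolated)
Conditions: TsCl (1.05 equiv), Et3N, Bu2SnO (2 mol %), CH2Cl2, 0 °C; then K2CO3, MeOH, rt
Reagents that add atoms: none
Why: Tin-catalysed selective sulfonylation of the primary hydroxyl, then intramolecular Williamson closure (3-exo-tet) by the C2 alkoxide; no bond to a stereocentre is broken.

Step 14
Reactants: 20 (2R)-6-methyl-2-[(2S)-oxiran-2-yl]hept-5-en-2-ol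
Product: 22 (5S,6R)-6,10-dimethylundec-9-en-1-yne-5,6-diol, via silylalkyne diol 21 (not isolated)
Conditions: 1-(trimethylsilyl)propyne (3 equiv), n-BuLi (3 equiv), THF, −78 → −20 °C; 20, −78 °C → rt; then MeOH, K2CO3, rt
Reagents that add atoms: 1-(trimethylsilyl)propyne, CC#C[Si](C)(C)C
Why: SN2 opening of the terminal epoxide at its CH2 carbon by the propargylic lithium reagent (one equivalent is consumed by the tertiary hydroxyl), then base-catalysed methanolysis of the alkynyl C–Si bond.

Step 15
Reactants: 22 (5S,6R)-6,10-dimethylundec-9-en-1-yne-5,6-diol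
Product: 24 (1E,5S,6R)-1-iodo-2,6,10-trimethylundeca-1,9-diene-5,6-diol, via alkenylalane 23 (not isolated)
Conditions: Me3Al (5 equiv), Cp2ZrCl2 (0.5 equiv), CH2Cl2, 0 °C → rt; then I2, THF, −30 → 0 °C
Reagents that add atoms: trimethylaluminium (Me3Al), C[Al](C)C; iodine, II
Why: Negishi zirconium-catalysed carboalumination: syn addition of methyl and aluminium across the terminal alkyne (methyl to the internal carbon), then iodinolysis of the alkenyl–Al bond with retention, which should give the (E)-iodoalkene; the hydroxyls are masked in situ as aluminium alkoxides.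

Step 16
Reactants: 24 (1E,5S,6R)-1-iodo-2,6,10-trimethylundeca-1,9-diene-5,6-diol
Product: 25 (4S,5R)-4-[(3E)-4-iodo-3-methylbut-3-en-1-yl]-2,2,5-trimethyl-5-(4-methylpent-3-en-1-yl)-1,3-dioxolane
Conditions: 2,2-dimethoxypropane, PPTS (cat.), CH2Cl2, rt
Reagents that add atoms: 2,2-dimethoxypropane, COC(C)(C)OC
Why: Acid-catalysed transacetalisation gives the acetonide, which removes the acidic hydroxyls before the organozinc coupling.

Step 17
Reactants: 15 (2R)-2-(2-iodoethyl)-6-(methoxymethoxy)-2,8-dimethylchroman; 25 (4S,5R)-4-[(3E)-4-iodo-3-methylbut-3-en-1-yl]-2,2,5-trimethyl-5-(4-methylpent-3-en-1-yl)-1,3-dioxolane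
Product: 27 (2S)-6-(methoxymethoxy)-2,8-dimethyl-2-{(3E)-4-methyl-6-[(4S,5R)-2,2,5-trimethyl-5-(4-methylpent-3-en-1-yl)-1,3-dioxolan-4-yl]hex-3-en-1-yl}chroman, via alkylzinc iodide 26 (not isolated)
Conditions: 15, Zn dust (activated with BrCH2CH2Br and Me3SiCl), LiCl, THF, 40 °C; then 25, Pd(PPh3)4 (5 mol %), THF, rt → 50 °C
Reagents that add atoms: none
Why: Negishi cross-coupling: zinc inserts into the primary C–I bond and the alkylzinc couples with the alkenyl iodide under Pd catalysis with retention of the (E)-geometry; acetals and the trisubstituted olefin are tolerated.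

Step 18
Reactants: 27 (2S)-6-(methoxymethoxy)-2,8-dimethyl-2-{(3E)-4-methyl-6-[(4S,5R)-2,2,5-trimethyl-5-(4-methylpent-3-en-1-yl)-1,3-dioxolan-4-yl]hex-3-en-1-yl}chroman
Product: 28 (2S)-2-[(3E,7S,8R)-7,8-dihydroxy-4,8,12-trimethyltrideca-3,11-dien-1-yl]-2,8-dimethylchroman-6-ol
Conditions: 3 M aq. HCl, MeOH–THF, rt
Reagents that add atoms: none
Why: Acid-catalysed cleavage of both acetals (aryl MOM ether and acetonide) under conditions that should leave the trisubstituted olefins, the tertiary alcohol and the tertiary ether carbon C2 intact.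

## Compound list

1 | 2-hydroxy-3-methylbenzoic acid | Cc1cccc(C(=O)O)c1O | starting material
2 | 2-hydroxy-3-methyl-5-(sulfooxy)benzoic acid (present as its salt in the basic medium) | Cc1cc(OS(=O)(=O)O)cc(C(=O)O)c1O | intermediate
3 | 2,5-dihydroxy-3-methylbenzoic acid | Cc1cc(O)cc(C(=O)O)c1O | intermediate
4 | methyl 2,5-dihydroxy-3-methylbenzoate | COC(=O)c1cc(O)cc(C)c1O | intermediate
5 | methyl 2-hydroxy-5-(methoxymethoxy)-3-methylbenzoate | COC(=O)c1cc(OCOC)cc(C)c1O | intermediate
6 | (R)-butane-1,3-diol | C[C@@H](O)CCO | starting material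
7 | (R)-4-(benzyloxy)butan-2-ol | C[C@@H](O)CCOCc1ccccc1 | intermediate
8 | methyl 2-{[(2S)-4-(benzyloxy)butan-2-yl]oxy}-5-(methoxymethoxy)-3-methylbenzoate | C[C@@H](CCOCc1ccccc1)Oc1c(C)cc(OCOC)cc1C(=O)OC | intermediate
9 | 2-{[(2S)-4-(benzyloxy)butan-2-yl]oxy}-5-(methoxymethoxy)-3-methylbenzoic acid | C[C@@H](CCOCc1ccccc1)Oc1c(C)cc(OCOC)cc1C(=O)O | intermediate
10 | mixed isobutyl carbonic anhydride of acid 9 | C[C@@H](CCOCc1ccccc1)Oc1c(C)cc(OCOC)cc1C(=O)OC(=O)OCC(C)C | intermediate
11 | 1-{2-[(2S)-4-(benzyloxy)butan-2-yl]oxy-5-(methoxymethoxy)-3-methylphenyl}-2-diazoethan-1-one | C[C@@H](CCOCc1ccccc1)Oc1c(C)cc(OCOC)cc1C(=O)C=[N+]=[N-] | intermediate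
12 | (2S)-2-[2-(benzyloxy)ethyl]-6-(methoxymethoxy)-2,8-dimethylchroman-4-one | O=C1C[C@](C)(CCOCc2ccccc2)Oc2c(C)cc(OCOC)cc12 | intermediate
13 | (2S)-2-[2-(benzyloxy)ethyl]-6-(methoxymethoxy)-2,8-dimethylchroman-4-ol (C4 epimers) | OC1C[C@](C)(CCOCc2ccccc2)Oc2c(C)cc(OCOC)cc12 | intermediate
14 | 2-[(2R)-6-(methoxymethoxy)-2,8-dimethylchroman-2-yl]ethan-1-ol | C[C@]1(CCO)CCc2cc(OCOC)cc(C)c2O1 | intermediate
15 | (2R)-2-(2-iodoethyl)-6-(methoxymethoxy)-2,8-dimethylchroman | C[C@]1(CCI)CCc2cc(OCOC)cc(C)c2O1 | intermediate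
16 | geraniol | CC(C)=CCC/C(C)=C/CO | starting material
17 | (2S,3S)-2,3-epoxygeraniol | CC(C)=CCC[C@]1(C)O[C@H]1CO | intermediate
18 | (2S,3R)-3,7-dimethyloct-6-ene-1,2,3-triol | CC(C)=CCC[C@@](C)(O)[C@@H](O)CO | intermediate
19 | (2S,3R)-2,3-dihydroxy-3,7-dimethyloct-6-en-1-yl 4-methylbenzenesulfonate | CC(C)=CCC[C@@](C)(O)[C@@H](O)COS(=O)(=O)c1ccc(C)cc1 | intermediate
20 | (2R)-6-methyl-2-[(2S)-oxiran-2-yl]hept-5-en-2-ol | CC(C)=CCC[C@@](C)(O)[C@@H]1CO1 | intermediate
21 | (5S,6R)-6,10-dimethyl-1-(trimethylsilyl)undec-9-en-1-yne-5,6-diol | CC(C)=CCC[C@@](C)(O)[C@@H](O)CCC#C[Si](C)(C)C | intermediate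
22 | (5S,6R)-6,10-dimethylundec-9-en-1-yne-5,6-diol | CC(C)=CCC[C@@](C)(O)[C@@H](O)CCC#C | intermediate
23 | (E)-alkenyldimethylalane from 22, both hydroxyls as dimethylaluminium alkoxides | CC(C)=CCC[C@@](C)(O[Al](C)C)[C@@H](O[Al](C)C)CC/C(C)=C/[Al](C)C | intermediate
24 | (1E,5S,6R)-1-iodo-2,6,10-trimethylundeca-1,9-diene-5,6-diol | CC(C)=CCC[C@@](C)(O)[C@@H](O)CC/C(C)=C/I | intermediate
25 | (4S,5R)-4-[(3E)-4-iodo-3-methylbut-3-en-1-yl]-2,2,5-trimethyl-5-(4-methylpent-3-en-1-yl)-1,3-dioxolane | CC(C)=CCC[C@@]1(C)OC(C)(C)O[C@H]1CC/C(C)=C/I | intermediate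
26 | {2-[(2R)-6-(methoxymethoxy)-2,8-dimethylchroman-2-yl]ethyl}zinc iodide | C[C@]1(CC[Zn]I)CCc2cc(OCOC)cc(C)c2O1 | intermediate
27 | (2S)-6-(methoxymethoxy)-2,8-dimethyl-2-{(3E)-4-methyl-6-[(4S,5R)-2,2,5-trimethyl-5-(4-methylpent-3-en-1-yl)-1,3-dioxolan-4-yl]hex-3-en-1-yl}chroman | CC(C)=CCC[C@@]1(C)OC(C)(C)O[C@H]1CC/C(C)=C/CC[C@@]2(C)CCc3cc(OCOC)cc(C)c3O2 | intermediate
28 | (2S)-2-[(3E,7S,8R)-7,8-dihydroxy-4,8,12-trimethyltrideca-3,11-dien-1-yl]-2,8-dimethylchroman-6-ol | CC(C)=CCC[C@@](C)(O)[C@@H](O)CC/C(C)=C/CC[C@@]1(C)CCc2cc(O)cc(C)c2O1 | target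

## Step count and risks

Total step count: 18.
Longest linear sequence: 11 steps (steps 1, 2, 3, 5, 6, 7, 8, 9, 10, 17, 18).

The three steps most likely to fail:

**Step 8.** The carbenoid may be diverted onto the lone pair of O1 (five-membered oxonium ylide, then 1,2-shift or β-elimination of the side chain) instead of inserting into the methine C–H bond. The fallback sets out from 5 and comes back at 12, closing ring B through the O1–C2 bond instead. Ester 5 is converted with MeNH(OMe)·HCl and iPrMgCl (THF, −10 °C) into the Weinreb amide 2-hydroxy-N-methoxy-5-(methoxymethoxy)-N,3-dimethylbenzamide F1. MeMgBr (THF, 0 °C) then gives the methyl ketone 1-[2-hydroxy-5-(methoxymethoxy)-3-methylphenyl]ethan-1-one F2. Kabbe condensation of F2 with commercial 4-(benzyloxy)butan-2-one and pyrrolidine (MeOH, reflux; aldol condensation then oxa-Michael closure) should give racemic 2-[2-(benzyloxy)ethyl]-6-(methoxymethoxy)-2,8-dimethylchroman-4-one F3. Preparative chromatography on a chiral stationary phase then separates 12 from its enantiomer (2R)-2-[2-(benzyloxy)ethyl]-6-(methoxymethoxy)-2,8-dimethylchroman-4-one F4.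

**Step 12.** Regiocontrol or clean inversion may be lost in the epoxide opening (water attack at C2, or a carbocation-like opening at C3 with partial retention), which would erode the enantiomeric or diastereomeric purity of the diol. The fallback sets out from 16 and comes back at 18 without any substitution at the tertiary carbon. Geraniol is epoxidised under the conditions of step 11 but with D-(−)-diethyl tartrate to give (2R,3R)-2,3-epoxygeraniol F5. Treatment with aq. NaOH in t-BuOH at 70 °C should then effect Payne rearrangement (the C1 alkoxide attacks C2 with inversion) and hydroxide opening of the resulting terminal epoxide at C1. This gives 18 with C3 retained and C2 inverted.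

**Step 9.** Hydrogenolysis may stall at the benzylic alcohol, or the acidic medium may promote retro-oxa-Michael ring opening of the chromanone and scramble C2. The fallback sets out from 12 and comes back at 14, replacing benzylic hydrogenolysis by hydrazone reduction. Ketone 12 is condensed with TsNHNH2 (EtOH, 50 °C) to the tosylhydrazone N′-[(2R)-2-[2-(benzyloxy)ethyl]-6-(methoxymethoxy)-2,8-dimethylchroman-4-ylidene]-4-methylbenzenesulfonohydrazide F6. Reduction with catecholborane (CHCl3, 0 °C), then NaOAc·3H2O at reflux, should give (2R)-2-[2-(benzyloxy)ethyl]-6-(methoxymethoxy)-2,8-dimethylchroman F7. Neutral hydrogenolysis of the benzyl ether (H2, 10% Pd/C, EtOAc, rt) then gives 14.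

## Further compounds

F1 | step 8 | 2-hydroxy-N-methoxy-5-(methoxymethoxy)-N,3-dimethylbenzamide | CON(C)C(=O)c1cc(OCOC)cc(C)c1O
F2 | step 8 | 1-[2-hydroxy-5-(methoxymethoxy)-3-methylphenyl]ethan-1-one | CC(=O)c1cc(OCOC)cc(C)c1O
F3 | step 8 | racemic 2-[2-(benzyloxy)ethyl]-6-(methoxymethoxy)-2,8-dimethylchroman-4-one | O=C1CC(C)(CCOCc2ccccc2)Oc2c(C)cc(OCOC)cc12
F4 | step 8 | (2R)-2-[2-(benzyloxy)ethyl]-6-(methoxymethoxy)-2,8-dimethylchroman-4-one | O=C1C[C@@](C)(CCOCc2ccccc2)Oc2c(C)cc(OCOC)cc12
F5 | step 12 | (2R,3R)-2,3-epoxygeraniol | CC(C)=CCC[C@@]1(C)O[C@@H]1CO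
F6 | step 9 | N′-[(2R)-2-[2-(benzyloxy)ethyl]-6-(methoxymethoxy)-2,8-dimethylchroman-4-ylidene]-4-methylbenzenesulfonohydrazide | Cc1ccc(cc1)S(=O)(=O)NN=C1C[C@](C)(CCOCc2ccccc2)Oc2c(C)cc(OCOC)cc12
F7 | step 9 | (2R)-2-[2-(benzyloxy)ethyl]-6-(methoxymethoxy)-2,8-dimethylchroman | C[C@]1(CCOCc2ccccc2)CCc2cc(OCOC)cc(C)c2O1
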